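**Compound numbers used throughout**

1 (2E,6E)-farnesol · 2 (2E,6E)-farnesyl chloride · 3 (2E,6E)-farnesyl diphosphate · 4 (7R)-hedycaryol, i.e. (1E,4E,7R)-germacra-1(10),4-dien-11-ol · 5 phloroglucinol · 6 bis-iminium dichloride from 5 (not isolated) · 7 2,4-diformylphloroglucinol · 8 isovaleraldehyde · 9 o-quinone methide from 7 and 8 (not isolated) · 10 target

The terpene part carries eudesmane/germacrane numbers C1–C15. The aromatic carbons are primed, and C9' is the benzylic carbon.

## Analysis of the target

The target (10) is a C28 meroterpenoid. A trans-fused eudesmane (ring A: C1–C5 and C10; ring B: C5–C10) is joined through C1 to a benzylic methine, C9', which also carries an isobutyl group and a 3,5-diformylphloroglucinol ring. There are six stereocentres: C1 (S), C4 (R), C5 (R), C7 (R), C10 (S) and C9' (S). On the decalin the C10 methyl, the C4 methyl, the C7 hydroxyisopropyl group and the C1 side chain are β, while H5 and the C4 hydroxyl are α. The two methyls are therefore 1,3-diaxial, and the C1 and C7 substituents and the C4 hydroxyl are equatorial. C9' lies outside the rings and is tied to them only through the C1–C9' bond. The aromatic part is a vinylogous acid with two chelated aldehydes, and both alcohols are tertiary and dehydrate readily under acid, so late dealkylation or deprotection with Lewis acids would be costly. The hard points are two. The C1–C9' bond joins a secondary carbon next to quaternary C10 to a fully substituted benzylic carbon. The axial methyl and equatorial hydroxyl at C4 are the reverse of what a methyl nucleophile delivers to a 4-ketone. The structure offers its own solution: a carbon substituent at C1, the C5–C10 bond and oxygen at C4, all mutually anti, are the result of two anti additions across the E alkenes of a germacra-1(10),4-diene. C7 with its C11 carbinol and the C6–C7 bond are what a germacrane-forming cyclase makes from a farnesyl chain, and the strategy rests on this feature.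

## Retrosynthetic reasoning

**10 to 4 and 9.** Three bonds are cut together: C1–C9', C5–C10 and the C4–O bond. Cutting C1–C9' alone would leave an intact eudesmane whose C1 is a hindered, unactivated carbon with no handle for stereocontrolled bond formation. Cutting it together with C5–C10 makes C1 the nucleophilic end of the C1=C10 alkene of 4 and makes C9' the electrophilic carbon of 9. The four ring stereocentres C1, C10, C5 and C4 then follow from the E geometry of the two alkenes and from anti addition. Their absolute sense follows from C7, which holds the ten-membered ring in the crown conformer with the carbinol equatorial. The forward reaction has to achieve four things: attack at C1 and not at C5, closure of C5–C10 before the cation is lost in another way, hydration at C4 in place of proton loss, and a facial preference at C9'.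

**9 to 7 and 8.** The exocyclic C9'=C1' bond is cut in the sense of a Knoevenagel condensation at the one free ring position of 7. Compound 9 is too electrophilic to store, so it has to be formed in the presence of 4. The gain is that the complete aromatic unit, with both aldehydes and all three free hydroxyls, enters without protecting groups.

**7 to 5.** The two aryl–formyl bonds are cut. Compound 5 is symmetrical, so only one diformyl isomer can form, and the iminium stage 6 limits the degree of substitution. The forward reaction must stop after two formylations.

**4 to 3.** The C6–C7 bond (farnesyl C1–C10) and the C11–O bond are cut. This is the only disconnection that delivers the ten-membered ring, both E alkenes and the C7 stereocentre in one operation and at ambient temperature. That matters because 4 undergoes Cope rearrangement on warming and transannular cyclisation with acid. No small reagent folds an open-chain triene into one enantiomer of an E,E-cyclodecadienol, so the step is given to a terpene cyclase. The forward reaction must ionise the allylic diphosphate, close the 1,10 bond on one face of the distal alkene and capture the tertiary cation with a bound nucleophile.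

**3 to 2 to 1.** The C1–O–P linkage is cut back to the allylic chloride 2 and then to alcohol 1, which already has the 2E,6E geometry. The gain is that the precursor of the key step is reached in two steps. The forward chemistry must not transpose the allylic system or erode the 2E alkene.

## Alternatives that were turned down

**Alternative 1:** The disconnection is the aromatic ring itself. The ring is built on C9' from the siloxyalkyne A3, which is carried by a bis-silylated eudesmanediol, and 3-ethoxycyclobut-2-en-1-one A2, to give phenol A1.
- Forward key step: A2 opens thermally to a vinylketene, which adds across the electron-rich alkyne. The new cyclobutenone opens to a dienylketene, and a six-electron electrocyclisation with tautomerisation closes the arene, forming three ring C–C bonds.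
- For: no electrophilic substitution is needed at the crowded benzylic position. The pericyclic cascade tolerates silyl ethers. C9' and C1 are fixed before the arene exists and could be set by reagent control, so on the C9' configuration this alternative is stronger than the chosen route.
- Against: the whole eudesmane with its five ring stereocentres, plus an alkynyl ether on a hindered carbon, must be made first, and the alternative offers nothing for that. The three differentiated oxygens of A1 are wasted on a target with three free hydroxyls. The ethyl ether would have to be cleaved and two formyl groups introduced next to a bulky ortho substituent, in the presence of two tertiary alcohols protected only as labile trimethylsilyl ethers.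
- Comparison: well over fifteen steps are to be expected, against five. In place of control at C9', the chosen route forms the C1–C9' bond, ring closure and four stereocentres in one step and uses the arene with its final substitution.

**Alternative 2:** The disconnection cuts C5–C10 and C6–C7 in a Diels–Alder sense. An open-chain trienone gives the decalone A4.
- Forward key step: the vinyl ketone (C5=C6, carbonyl at C4) adds intramolecularly across the diene that runs from C10 to C7. Base then equilibrates C5, which is α to the ketone, to the trans ring fusion.
- For: both rings and quaternary C10 form in one step. The trans fusion is reached thermodynamically. The C1/C9' pair is set in the open chain by dependable acyclic methods, so the alternative is again stronger at C9'.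
- Against: a Z-diene reaches the s-cis conformation with difficulty and has a 1,5-hydrogen shift as an escape. Its terminus C10 is fully substituted, so forcing conditions are needed. The facial sense relative to C1 is not secured. After the key step the C8=C9 alkene must be reduced. A methyl nucleophile would add to the 4-ketone from the α face, away from the axial C10 methyl, and give the wrong C4 epimer, so a detour through the exocyclic alkene is needed. Three aryl methyl ethers must then be cleaved beside two tertiary alcohols, and two aldehydes introduced.
- Comparison: about eighteen to twenty steps. The chosen route obtains the correct C4 configuration directly, because oxygen, not carbon, enters equatorially at C4.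

**Alternative 3:** The disconnection cuts C5–C10 and C8–C9, ring B only. Methacrolein A6 and the (E)-diene A7 give the exo adduct A5.
- Forward key step: a chiral cationic oxazaborolidine Lewis acid binds A6. The α-methyl group enforces the exo mode, and the diene adds with C5 bonding to C10.
- For: the step is catalytic, either enantiomer is available, and it needs no protein. On availability of the catalyst, scalability and predictability of absolute configuration it is stronger than an enzyme-dependent key step. The formyl carbon becomes C1 and offers a handle for analogues.
- Against: only two of the six stereocentres and one ring are made. C7 is still sp2 in A5 and needs a face-selective reduction. Ring A has to be annulated. C1 must then be substituted next to quaternary C10 with control of C1 and C9'. The C4 carbinol meets the same axial-methyl problem, and the arene must still be attached and formylated, all with silyl and ketal protection.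
- Comparison: more than fifteen steps. The chosen route depends on one recombinant enzyme but then needs a single further step and no protecting group.

Key step: step 3

Remark: 3 is drawn as the free acid. It is isolated and used as its ammonium salt after cation exchange, and the counter-ions are spectators.

## Route

**Step 1**
Reactants: 1 (2E,6E)-farnesol
Product: 2 (2E,6E)-farnesyl chloride
Conditions: NCS (1.1 equiv), Me2S (1.2 equiv), CH2Cl2, −30 °C → 0 °C; used crude
Reagents that add atoms: N-chlorosuccinimide, O=C1CCC(=O)N1Cl
Why: Corey–Kim chlorination: the chlorosulfonium salt converts the hydroxyl into an alkoxysulfonium leaving group, which chloride displaces at the primary carbon (SN2) without allylic transposition or loss of the 2E geometry.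

**Step 2**
Reactants: 2 (2E,6E)-farnesyl chloride
Product: 3 (2E,6E)-farnesyl diphosphate
Conditions: (Bu4N)3HP2O7 (2 equiv), MeCN, 25 °C; Dowex 50W (NH4+ form), aq NH4HCO3/iPrOH; cellulose chromatography; lyophilisation
Reagents that add atoms: tris(tetrabutylammonium) hydrogen diphosphate, CCCC[N+](CCCC)(CCCC)CCCC.CCCC[N+](CCCC)(CCCC)CCCC.CCCC[N+](CCCC)(CCCC)CCCC.OP(=O)([O-])OP(=O)([O-])[O-]
Why: SN2 displacement of the primary allylic chloride by the weakly basic diphosphate anion in a dipolar aprotic solvent, the standard route to prenyl diphosphates; no stereocentre is formed and the alkenes are untouched.

**Step 3 (key step)**
Reactants: 3 (2E,6E)-farnesyl diphosphate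
Product: 4 (7R)-hedycaryol
Conditions: recombinant plant (7R)-hedycaryol synthase, MgCl2 (10 mM), HEPES buffer pH 7.5, dithiothreitol, 10% glycerol, 28 °C, pentane overlay; pentane phase dried over K2CO3, concentrated below 20 °C, used at once
Reagents that add atoms: water, O
Why: The magnesium ions held by the aspartate-rich motifs of the enzyme bind the diphosphate of 3 and ionise the C1–O bond to the (2E,6E)-farnesyl cation. The distal C10=C11 π bond, folded under C1 by the active-site contour, attacks C1 (farnesyl numbering), which forms the C6–C7 bond of the eudesmane numbering and leaves the tertiary C11 cation; a bound water captures it and the proton passes to the diphosphate. The closest known reaction type is class 1 sesquiterpene synthase catalysis, and hedycaryol synthases carry out exactly this conversion in vitro. The ten-membered ring closes by a 1,10 cation–olefin macrocyclisation that is exo with respect to the attacking alkene and Markovnikov, with the charge on the exocyclic C11. The single new stereocentre, C7, is set by the face of the C10=C11 alkene that the protein presents to C1, so an enzyme of the plant type that delivers the (7R) antipode must be chosen, and this is checked on a sample by thermal and acid conversion into the known (7R) series. The step needs 1,10- over 1,11- and 1,6-closure, retention of both E alkenes without passage through the tertiary allylic diphosphate, and capture by water in place of proton loss; all of these are properties of the active site, and the substrate contributes only its 2E,6E geometry. The pentane overlay removes 4 from protein and buffer, and the low temperature of work-up suppresses Cope rearrangement and acid-induced transannular cyclisation.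

**Step 4**
Reactants: 5 phloroglucinol
Product: 7 2,4-diformylphloroglucinol, via bis-iminium dichloride 6 (not isolated)
Conditions: POCl3 (2.2 equiv), DMF, 1,4-dioxane, 0 °C → 25 °C; then H2O, 25 °C; recrystallisation
Reagents that add atoms: N,N-dimethylformamide, CN(C)C=O; water, O
Why: Vilsmeier–Haack formylation: the chloroiminium ion substitutes the electron-rich ring twice to give 6, whose two iminium groups slow a third substitution at the stated stoichiometry, and water hydrolyses 6 to the dialdehyde; the symmetry of 5 allows only one diformyl isomer.

**Step 5**
Reactants: 4 (7R)-hedycaryol; 7 2,4-diformylphloroglucinol; 8 isovaleraldehyde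
Product: 10 target, via o-quinone methide 9 (not isolated)
Conditions: 7 (2 equiv), 8 (3 equiv, added slowly), ethylenediammonium diacetate (20 mol%), NaOAc (2 equiv), MeCN/H2O 2:1, 25 °C, Ar, dark; reversed-phase HPLC
Reagents that add atoms: water, O
Why: Proposed new method: Knoevenagel condensation of 7 with 8 (iminium catalysis, then loss of the amine) gives the doubly formyl-activated o-quinone methide 9, whose exocyclic carbon should be attacked by C1 of 4 on the outer face of the crown conformer that holds the C7 carbinol equatorial, while the C4=C5 π bond closes C5–C10 anti to the new C1–C9' bond and the medium hydrates the C4 cation on the equatorial α face, so that two anti additions across E alkenes give the trans-decalin with C1 (S), C10 (S), C5 (R) and C4 (R). The closest known reaction types are the proton-initiated transannular cyclisation and hydration of germacra-1(10),4-dienes to eudesmane-4-ols and the Knoevenagel/o-quinone methide capture by trisubstituted alkenes of medium-ring terpenes. C9' (S) rests only on the isobutyl group lying on the outside of the oxadiene and on the C1 hydrogen, not C2, lying under the quinone methide ring, so the C9' epimer is expected as a co-product and is removed by HPLC.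

## Compound list

1 | (2E,6E)-farnesol | CC(C)=CCC/C(C)=C/CC/C(C)=C/CO | starting material
2 | (2E,6E)-farnesyl chloride | CC(C)=CCC/C(C)=C/CC/C(C)=C/CCl | intermediate
3 | (2E,6E)-farnesyl diphosphate (handled as ammonium salt) | CC(C)=CCC/C(C)=C/CC/C(C)=C/COP(=O)(O)OP(=O)(O)O | intermediate
4 | (7R)-hedycaryol, (1E,4E,7R)-germacra-1(10),4-dien-11-ol | C1/C=C(C)/CC[C@@H](C(C)(C)O)C/C=C(C)/C1 | intermediate
5 | phloroglucinol | Oc1cc(O)cc(O)c1 | starting material
6 | bis(N,N-dimethyliminium) dichloride of 2,4-diformylphloroglucinol (not isolated) | C[N+](C)=Cc1c(O)cc(O)c(C=[N+](C)C)c1O.[Cl-].[Cl-] | intermediate
7 | 2,4-diformylphloroglucinol (2,4,6-trihydroxybenzene-1,3-dicarbaldehyde) | O=Cc1c(O)cc(O)c(C=O)c1O | intermediate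
8 | isovaleraldehyde | CC(C)CC=O | starting material
9 | o-quinone methide, 3,5-diformyl-4,6-dihydroxy-2-(3-methylbutylidene)cyclohexa-3,5-dien-1-one (not isolated; exocyclic alkene geometry not fixed) | CC(C)CC=C1C(=O)C(C=O)=C(O)C(C=O)=C1O | intermediate
10 | (1S,4R,5R,7R,10S)-1-[(1S)-1-(3,5-diformyl-2,4,6-trihydroxyphenyl)-3-methylbutyl]eudesmane-4,11-diol | CC(C)C[C@H](c1c(O)c(C=O)c(O)c(C=O)c1O)[C@@H]1CC[C@@](C)(O)[C@@H]2C[C@H](C(C)(C)O)CC[C@]21C | target

**Total step count:** 5. **Longest linear sequence:** 4 steps (steps 1, 2, 3 and 5).

## Steps least certain to work

**Step 5 (union).** Several processes can divert it.
- The acidic phenol 7 may protonate C1 of 4 and start the transannular cyclisation before any C–C bond forms.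
- The quinone methide may attack C5 of the C4=C5 alkene, where no transannular partner exists.
- The C10 cation may collapse onto the phenoxide oxygen without closure of C5–C10.
- The C4 cation may lose a proton instead of being hydrated.
- Facial discrimination at C9' may be poor.
- 9 may be consumed by a second molecule of 7.

Fallback, in known chemistry, from 4, 7 and 8: the domino Knoevenagel/hetero-Diels–Alder reaction is run in a dry, non-ionising medium (ethylenediammonium diacetate, CH2Cl2, 4 Å molecular sieves, 20 °C). It adds the oxadiene of 9 suprafacially across C1=C10 and gives the chroman F1, in which C9' is bonded to C1 and the aryl oxygen to C10. The compact cycloaddition transition state sets the C9'/C1 relationship, and regio- and stereoisomers can be separated at this stage on base-deactivated silica. F1 is then solvolysed in acetone/H2O 1:1 with pyridinium p-toluenesulfonate at 0–20 °C. The tertiary C10–O bond to the acidic phenol ionises with participation of the C4=C5 alkene, which inverts C10, and C4 is hydrated. The route is rejoined at 10.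

**Step 3 (key step).** Turnover may stall through precipitation of magnesium diphosphate and product inhibition. An imperfect active site may let the cation lose a proton or close in another mode. Compound 4 may be lost by acid-induced cyclisation or Cope rearrangement during isolation.

Fallback from 1: the alcohol is fed to Escherichia coli cells that co-express the same synthase with a kinase pair that phosphorylates farnesol, under a dodecane overlay at 28 °C. Compound 3 is then formed and consumed inside the cell at low concentration, and 4 is drawn into the overlay as it forms. The overlay is used directly in step 5, so the route is rejoined at 4. This fallback makes no new compound F0.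

**Step 2 (diphosphate formation).** The allylic chloride may hydrolyse, ionise with allylic transposition or eliminate, and material may be lost in ion exchange and cellulose chromatography.

Fallback from 1: the phosphate, not the carbon, is activated. Bis(triethylammonium) hydrogen phosphate and Cl3CCN in MeCN at 25 °C phosphorylate the alcohol to farnesyl phosphate F2, and a second phosphoryl transfer in the same medium gives 3 after ion-exchange separation from the mono- and triphosphates. The C–O bond is never broken, so transposition is excluded. The route is rejoined at 3.

**Step 4 (diformylation).** Under- and over-formylation may give mixtures that are hard to separate.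

Fallback from 5: O-methylation (Me2SO4, K2CO3, acetone) gives 1,3,5-trimethoxybenzene F3. Double Rieche formylation (Cl2CHOMe, TiCl4, CH2Cl2) gives 2,4,6-trimethoxybenzene-1,3-dicarbaldehyde F4, which is purified as a neutral compound. Chelation-assisted demethylation with BBr3 in CH2Cl2 returns the route to 7.

## Further compounds

F1 | step 5 | chroman from hetero-Diels–Alder addition of 9 across C1=C10 of 4, (1S,7R,10R,9'S,4E) | CC(C)C[C@@H]1c2c(O)c(C=O)c(O)c(C=O)c2O[C@]3(C)CC[C@@H](C(C)(C)O)C/C=C(C)/CC[C@@H]13
F0 | step 3 | none | none
F2 | step 2 | (2E,6E)-farnesyl phosphate | CC(C)=CCC/C(C)=C/CC/C(C)=C/COP(=O)(O)O
F3 | step 4 | 1,3,5-trimethoxybenzene | COc1cc(OC)cc(OC)c1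
F4 | step 4 | 2,4,6-trimethoxybenzene-1,3-dicarbaldehyde | COc1cc(OC)c(C=O)c(OC)c1C=O
A1 | alternative 1 | 2-substituted 5-ethoxy-3-(triisopropylsilyloxy)phenol on the 4,11-bis(trimethylsilyl) eudesmanediol | CC(C)C[C@H](c1c(O)cc(OCC)cc1O[Si](C(C)C)(C(C)C)C(C)C)[C@@H]2CC[C@@](C)(O[Si](C)(C)C)[C@@H]3C[C@H](C(C)(C)O[Si](C)(C)C)CC[C@]32C
A2 | alternative 1 | 3-ethoxycyclobut-2-en-1-one | CCOC1=CC(=O)C1
A3 | alternative 1 | C9'-bound (triisopropylsilyloxy)alkyne on the 4,11-bis(trimethylsilyl) eudesmanediol | CC(C)C[C@H](C#CO[Si](C(C)C)(C(C)C)C(C)C)[C@@H]1CC[C@@](C)(O[Si](C)(C)C)[C@@H]2C[C@H](C(C)(C)O[Si](C)(C)C)CC[C@]21C
A4 | alternative 2 | trans-fused 15-nor-eudesm-8-en-4-one with the C1 side chain (2,4,6-trimethoxyphenyl) and C11 triethylsilyl ether | CC(C)C[C@H](c1c(OC)cc(OC)cc1OC)[C@@H]2CCC(=O)[C@@H]3C[C@H](C(C)(C)O[Si](CC)(CC)CC)C=C[C@]32C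
A5 | alternative 3 | exo cycloadduct, ring B with C10 formyl and methyl and C5 ketal branch | O=C[C@]1(C)CCC(C(C)(C)O[Si](C)(C)C(C)(C)C)=C[C@H]1C2(C)OCCO2
A6 | alternative 3 | methacrolein | C=C(C)C=O
A7 | alternative 3 | (E)-2-[4-(tert-butyldimethylsilyloxy)-4-methyl-3-methylidenepent-1-enyl]-2-methyl-1,3-dioxolane | C=C(/C=C/C1(C)OCCO1)C(C)(C)O[Si](C)(C)C(C)(C)C
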